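**Retrosynthetic overview**
1. Target 25 ⇐ silyl ether/methyl ester 23 ⇐ Still–Gennari olefination of the α-alkylated trifluoroethyl phosphonate 19 with 3-(furan-3-yl)propanal 22 (sets the Z-acrylate).
2. 19 ⇐ iodide 18 + trifluoroethyl phosphonoacetate; 18 ⇐ aldehyde 15 by methylenation and hydrozirconation–iodination (the aldehyde carbon becomes the first CH2 of the acid arm).
3. Stereocentre: 15 ⇐ prenal 13 + allylic bromide 12 by an amine-catalysed enantioselective dienamine α-allylation; the isopropenyl group arises by deconjugation of prenal.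
4. 12 ⇐ Negishi carboalumination (E-alkene) and Still–Gennari olefination (Z-allylic alcohol) ⇐ keto acetal 3 ⇐ mono-ozonolysis of 1,5-dimethylcycloocta-1,5-diene 1 (the ring supplies the central Z-alkene).
5. No ring is formed: the furan is bought as 3-bromofuran, and the only ring event is the opening of the eight-membered ring of 1 in step 1.

Assumption: 1 is used as the isomerically pure 1,5-dimethyl isomer (technical material is freed from the 1,6-dimethyl isomer by fractional distillation before use).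

**Route**

Step 1
Reactants: 1 (1Z,5Z)-1,5-dimethylcycloocta-1,5-diene
Product: 3 (Z)-9,9-dimethoxy-6-methylnon-5-en-2-one, via keto aldehyde 2 (not isolated)
Conditions: O3 (0.9 equiv), CH2Cl2/MeOH 4:1, −78 °C; Me2S, −78 °C to rt; TsOH·H2O (2 mol%), 0 °C, 30 min; NaHCO3
Reagents that add atoms: ozone, [O-][O+]=O; methanol, CO
Why: Ozonolysis with reductive work-up cleaves one of the two equivalent trisubstituted alkenes when ozone is kept below one equivalent, the ring origin fixes the remaining alkene as Z, and under brief acid catalysis in methanol the aldehyde is acetalised much faster than the methyl ketone (chemoselective acetalisation).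

Step 2
Reactants: 3 (Z)-9,9-dimethoxy-6-methylnon-5-en-2-one
Product: 6 (Z)-4-methylnon-4-en-8-ynal, via enol phosphate 4 (not isolated), via alkyne acetal 5 (not isolated)
Conditions: LiN(i-Pr)2 (1.05 equiv), THF, −78 °C; ClP(O)(OEt)2; LiN(i-Pr)2 (2.3 equiv), −78 °C to rt; H2O; then 1 M HCl, THF, rt
Reagents that add atoms: water, O
Why: The methyl ketone is enolised kinetically on the methyl side, the enol phosphate loses diethyl phosphate under excess amide base to give the acetylide (Negishi conversion of a methyl ketone into a terminal alkyne), and the base-stable dimethyl acetal is then hydrolysed by aqueous acid.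

Step 3
Reactants: 6 (Z)-4-methylnon-4-en-8-ynal
Product: 7 ethyl (2Z,6Z)-2,6-dimethylundeca-2,6-dien-10-ynoate
Conditions: ethyl 2-[bis(2,2,2-trifluoroethoxy)phosphoryl]propanoate, KN(SiMe3)2, 18-crown-6, THF, −78 °C; then 6, −78 °C
Reagents that add atoms: ethyl 2-[bis(2,2,2-trifluoroethoxy)phosphoryl]propanoate, CCOC(=O)C(C)P(=O)(OCC(F)(F)F)OCC(F)(F)F
Why: Still–Gennari olefination: the trifluoroethyl phosphonate anion adds to the aldehyde and the adduct collapses quickly under kinetic control, which places the ester cis to the chain (Z), while the terminal alkyne and the trisubstituted alkene are inert.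

Step 4
Reactants: 7 ethyl (2Z,6Z)-2,6-dimethylundeca-2,6-dien-10-ynoate
Product: 8 (2Z,6Z)-2,6-dimethylundeca-2,6-dien-10-yn-1-ol
Conditions: i-Bu2AlH (2.3 equiv), CH2Cl2, −78 °C; aq. potassium sodium tartrate (KNaC4H4O6)
Reagents that add atoms: none
Why: i-Bu2AlH reduces the conjugated ester by 1,2-addition to the allylic alcohol without touching the alkene geometry or the alkyne (hydride reduction of an ester).

Step 5
Reactants: 8 (2Z,6Z)-2,6-dimethylundeca-2,6-dien-10-yn-1-ol
Product: 9 tert-butyl{[(2Z,6Z)-2,6-dimethylundeca-2,6-dien-10-yn-1-yl]oxy}dimethylsilane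
Conditions: TBSCl, imidazole, DMF, 0 °C to rt
Reagents that add atoms: tert-butyl(chloro)dimethylsilane, CC(C)(C)[Si](C)(C)Cl
Why: Standard silylation of a primary alcohol, which masks the hydroxyl for the organoaluminium, bromination and base steps that follow (silyl ether protection).

Step 6
Reactants: 9 tert-butyl{[(2Z,6Z)-2,6-dimethylundeca-2,6-dien-10-yn-1-yl]oxy}dimethylsilane
Product: 11 (2E,6Z,10Z)-12-{[tert-butyl(dimethyl)silyl]oxy}-3,7,11-trimethyldodeca-2,6,10-trien-1-ol, via alkenylalane 10 (not isolated)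
Conditions: AlMe3 (2.5 equiv), Cp2ZrCl2 (25 mol%), CH2Cl2, 0 °C to rt; solvent change to THF/hexane; n-BuLi (1.1 equiv), −78 °C; (CH2O)n, −78 °C to rt; aq. KNaC4H4O6
Reagents that add atoms: trimethylaluminium, C[Al](C)C; formaldehyde (as paraformaldehyde), C=O
Why: Negishi carboalumination: zirconium-catalysed syn addition of Me–Al across the terminal alkyne puts the methyl on the inner carbon and aluminium on the terminal carbon, and the derived alanate is hydroxymethylated by formaldehyde with retention, so the new trisubstituted alkene is E.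

Step 7
Reactants: 11 (2E,6Z,10Z)-12-{[tert-butyl(dimethyl)silyl]oxy}-3,7,11-trimethyldodeca-2,6,10-trien-1-ol
Product: 12 {[(2Z,6Z,10E)-12-bromo-2,6,10-trimethyldodeca-2,6,10-trien-1-yl]oxy}(tert-butyl)dimethylsilane
Conditions: CBr4, PPh3, CH2Cl2, −30 to 0 °C; used crude at once
Reagents that add atoms: tetrabromomethane, BrC(Br)(Br)Br
Why: Appel bromination replaces the primary allylic hydroxyl by bromide at low temperature without allylic transposition or loss of alkene geometry, and the silyl ether survives the neutral conditions.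

Step 8
Reactants: 12 {[(2Z,6Z,10E)-12-bromo-2,6,10-trimethyldodeca-2,6,10-trien-1-yl]oxy}(tert-butyl)dimethylsilane; 13 3-methylbut-2-enal (prenal)
Product: 15 (2R,4E,8Z,12Z)-14-{[tert-butyl(dimethyl)silyl]oxy}-5,9,13-trimethyl-2-(prop-1-en-2-yl)tetradeca-4,8,12-trienal, via dienamine 14 (not isolated)
Conditions: 13 (3 equiv), (R)-2-[diphenyl(trimethylsilyloxy)methyl]pyrrolidine (20 mol%), PhCO2H (20 mol%), 2,6-lutidine (1.3 equiv), Bu4NI (10 mol%), CHCl3, 0 °C, 36 h; quick filtration through Et3N-deactivated silica at 0 °C; used at once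
Reagents that add atoms: none
Why: Proposed new method: condensation of 13 with the secondary amine and loss of a γ-proton gives the s-trans dienamine 14, whose α-carbon (the largest HOMO coefficient, next to nitrogen) displaces bromide (iodide after halide exchange) from the unhindered primary terminus of 12 in an SN2 step, so the double bond is left out of conjugation as the isopropenyl group and the E-alkene of 12 is kept; the diphenyl(silyloxy)methyl arm of the R catalyst covers one face of the (E)-enamine so that the allyl group enters from the open Re face and gives the 2R aldehyde, the bulk at nitrogen holds back N-allylation, 2,6-lutidine takes up HBr, and the α-branched product iminium hydrolyses faster than it re-forms an enamine, which protects the new stereocentre; the closest known reaction types are the dienamine α-alkylation of enals with stabilised carbocations, the amine-catalysed SN2 α-benzylation of aldehydes and the Stork enamine allylation, none of which has been shown for a dienamine and an unactivated allylic bromide.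

Step 9
Reactants: 15 (2R,4E,8Z,12Z)-14-{[tert-butyl(dimethyl)silyl]oxy}-5,9,13-trimethyl-2-(prop-1-en-2-yl)tetradeca-4,8,12-trienal
Product: 16 tert-butyl{[(2Z,6Z,10E,13S)-2,6,10-trimethyl-13-(prop-1-en-2-yl)pentadeca-2,6,10,14-tetraen-1-yl]oxy}dimethylsilane
Conditions: Ph3PCH3Br, KN(SiMe3)2, THF, 0 °C; then 15, −78 to 0 °C
Reagents that add atoms: methyltriphenylphosphonium bromide, C[P+](c1ccccc1)(c1ccccc1)c1ccccc1.[Br-]
Why: Wittig methylenation: the unstabilised ylide adds to the aldehyde at −78 °C much faster than it deprotonates the α-position, so the stereocentre is kept and the former aldehyde carbon becomes part of a terminal vinyl group (the descriptor changes to S only because the priorities change).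

Step 10
Reactants: 16 tert-butyl{[(2Z,6Z,10E,13S)-2,6,10-trimethyl-13-(prop-1-en-2-yl)pentadeca-2,6,10,14-tetraen-1-yl]oxy}dimethylsilane
Product: 18 tert-butyl{[(2Z,6Z,10E,13S)-15-iodo-2,6,10-trimethyl-13-(prop-1-en-2-yl)pentadeca-2,6,10-trien-1-yl]oxy}dimethylsilane, via alkylzirconocene chloride 17 (not isolated)
Conditions: Cp2Zr(H)Cl (1.3 equiv), THF, rt, 1 h; then I2 (1.3 equiv), 0 °C
Reagents that add atoms: iodine, II
Why: Hydrozirconation with Cp2Zr(H)Cl is selective for the monosubstituted alkene over the 1,1-disubstituted and trisubstituted alkenes and places zirconium on the terminal carbon, and iodinolysis of the carbon–zirconium bond gives the primary iodide without touching the stereocentre (hydrozirconation–iodination).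

Step 11
Reactants: 18 tert-butyl{[(2Z,6Z,10E,13S)-15-iodo-2,6,10-trimethyl-13-(prop-1-en-2-yl)pentadeca-2,6,10-trien-1-yl]oxy}dimethylsilane
Product: 19 methyl (5R)-2-[bis(2,2,2-trifluoroethoxy)phosphoryl]-5-[(2E,6Z,10Z)-12-{[tert-butyl(dimethyl)silyl]oxy}-3,7,11-trimethyldodeca-2,6,10-trien-1-yl]-6-methylhept-6-enoate (both C-2 epimers)
Conditions: methyl 2-[bis(2,2,2-trifluoroethoxy)phosphoryl]acetate (2 equiv), NaH (1.9 equiv), THF, 0 °C; then 18, DMSO, 45 °C
Reagents that add atoms: methyl 2-[bis(2,2,2-trifluoroethoxy)phosphoryl]acetate, COC(=O)CP(=O)(OCC(F)(F)F)OCC(F)(F)F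
Why: SN2 alkylation of the stabilised sodium phosphonoacetate carbanion by the unhindered primary iodide (C-alkylation of a phosphonoacetate), run with excess phosphonate to hold back dialkylation; the new carbon next to phosphorus forms as both epimers, which does not matter because it becomes sp2 in step 13.

Step 12
Reactants: 20 3-bromofuran; 21 prop-2-en-1-ol
Product: 22 3-(furan-3-yl)propanal
Conditions: Pd(OAc)2 (3 mol%), Bu4NCl (1 equiv), NaHCO3 (2.5 equiv), DMF, 80 °C
Reagents that add atoms: none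
Why: Heck reaction under Jeffery conditions: zerovalent palladium formed from Pd(OAc)2 inserts into the C–Br bond, the furyl–palladium species adds to the terminal carbon of allyl alcohol, and β-hydride elimination toward the carbinol carbon gives an enol that tautomerises to the saturated aldehyde.

Step 13
Reactants: 19 methyl (5R)-2-[bis(2,2,2-trifluoroethoxy)phosphoryl]-5-[(2E,6Z,10Z)-12-{[tert-butyl(dimethyl)silyl]oxy}-3,7,11-trimethyldodeca-2,6,10-trien-1-yl]-6-methylhept-6-enoate; 22 3-(furan-3-yl)propanal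
Product: 23 methyl (2Z,5R)-5-[(2E,6Z,10Z)-12-{[tert-butyl(dimethyl)silyl]oxy}-3,7,11-trimethyldodeca-2,6,10-trien-1-yl]-2-[3-(furan-3-yl)propylidene]-6-methylhept-6-enoate
Conditions: 19, KN(SiMe3)2, 18-crown-6, THF, −78 °C; then 22, −78 °C
Reagents that add atoms: none
Why: Still–Gennari Horner–Wadsworth–Emmons olefination of an α-substituted bis(trifluoroethyl) phosphonate: fast, irreversible elimination from the kinetic adduct puts the ester cis to the aldehyde-derived chain, which is the Z acrylate of the target.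

Step 14
Reactants: 23 methyl (2Z,5R)-5-[(2E,6Z,10Z)-12-{[tert-butyl(dimethyl)silyl]oxy}-3,7,11-trimethyldodeca-2,6,10-trien-1-yl]-2-[3-(furan-3-yl)propylidene]-6-methylhept-6-enoate
Product: 25 (2Z,5R)-2-[3-(furan-3-yl)propylidene]-5-[(2E,6Z,10Z)-12-hydroxy-3,7,11-trimethyldodeca-2,6,10-trien-1-yl]-6-methylhept-6-enoic acid (CNP0258614.1), via hydroxy ester 24 (not isolated)
Conditions: Bu4NF, THF, rt; then LiOH, THF/MeOH/H2O, 45 °C; 1 M HCl to pH 3, 0 °C
Reagents that add atoms: lithium hydroxide, [Li+].[OH-]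
Why: Fluoride cleaves the silyl ether (desilylation) and hydroxide then saponifies the methyl ester; neither reagent can isomerise the trisubstituted alkenes or reach the stereocentre, and mild acidification at 0 °C spares the furan.

**Compound list**

1 | (1Z,5Z)-1,5-dimethylcycloocta-1,5-diene | C/C1=C/CC/C(C)=C\CC1 | starting material
2 | (Z)-4-methyl-8-oxonon-4-enal (keto aldehyde) | CC(=O)CC/C=C(/C)CCC=O | intermediate
3 | (Z)-9,9-dimethoxy-6-methylnon-5-en-2-one | CC(=O)CC/C=C(/C)CCC(OC)OC | intermediate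
4 | diethyl (5Z)-9,9-dimethoxy-6-methylnona-1,5-dien-2-yl phosphate (enol phosphate) | C=C(OP(=O)(OCC)OCC)CC/C=C(/C)CCC(OC)OC | intermediate
5 | (Z)-9,9-dimethoxy-6-methylnon-5-en-1-yne (alkyne acetal) | C#CCC/C=C(/C)CCC(OC)OC | intermediate
6 | (Z)-4-methylnon-4-en-8-ynal | C#CCC/C=C(/C)CCC=O | intermediate
7 | ethyl (2Z,6Z)-2,6-dimethylundeca-2,6-dien-10-ynoate | C#CCC/C=C(/C)CC/C=C(/C)C(=O)OCC | intermediate
8 | (2Z,6Z)-2,6-dimethylundeca-2,6-dien-10-yn-1-ol | C#CCC/C=C(/C)CC/C=C(/C)CO | intermediate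
9 | tert-butyl{[(2Z,6Z)-2,6-dimethylundeca-2,6-dien-10-yn-1-yl]oxy}dimethylsilane | C#CCC/C=C(/C)CC/C=C(/C)CO[Si](C)(C)C(C)(C)C | intermediate
10 | [(1E,5Z,9Z)-11-{[tert-butyl(dimethyl)silyl]oxy}-2,6,10-trimethylundeca-1,5,9-trien-1-yl]dimethylaluminium (alkenylalane) | C[Al](C)/C=C(\C)CC/C=C(/C)CC/C=C(/C)CO[Si](C)(C)C(C)(C)C | intermediate
11 | (2E,6Z,10Z)-12-{[tert-butyl(dimethyl)silyl]oxy}-3,7,11-trimethyldodeca-2,6,10-trien-1-ol | OC/C=C(\C)CC/C=C(/C)CC/C=C(/C)CO[Si](C)(C)C(C)(C)C | intermediate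
12 | {[(2Z,6Z,10E)-12-bromo-2,6,10-trimethyldodeca-2,6,10-trien-1-yl]oxy}(tert-butyl)dimethylsilane | BrC/C=C(\C)CC/C=C(/C)CC/C=C(/C)CO[Si](C)(C)C(C)(C)C | intermediate
13 | 3-methylbut-2-enal (prenal) | CC(C)=CC=O | starting material
14 | (R)-2-[diphenyl(trimethylsilyloxy)methyl]-1-[(1E)-3-methylbuta-1,3-dien-1-yl]pyrrolidine (dienamine) | C=C(C)/C=C/N1CCC[C@@H]1C(c1ccccc1)(c1ccccc1)O[Si](C)(C)C | intermediate
15 | (2R,4E,8Z,12Z)-14-{[tert-butyl(dimethyl)silyl]oxy}-5,9,13-trimethyl-2-(prop-1-en-2-yl)tetradeca-4,8,12-trienal | C=C(C)[C@@H](C/C=C(\C)CC/C=C(/C)CC/C=C(/C)CO[Si](C)(C)C(C)(C)C)C=O | intermediate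
16 | tert-butyl{[(2Z,6Z,10E,13S)-2,6,10-trimethyl-13-(prop-1-en-2-yl)pentadeca-2,6,10,14-tetraen-1-yl]oxy}dimethylsilane | C=C(C)[C@@H](C/C=C(\C)CC/C=C(/C)CC/C=C(/C)CO[Si](C)(C)C(C)(C)C)C=C | intermediate
17 | Cp2Zr(Cl)[(3S,5E,9Z,13Z)-15-{[tert-butyl(dimethyl)silyl]oxy}-6,10,14-trimethyl-3-(prop-1-en-2-yl)pentadeca-5,9,13-trien-1-yl] (alkylzirconocene chloride) | C=C(C)[C@@H](C/C=C(\C)CC/C=C(/C)CC/C=C(/C)CO[Si](C)(C)C(C)(C)C)CC[Zr](Cl)(C1C=CC=C1)C1C=CC=C1 | intermediate
18 | tert-butyl{[(2Z,6Z,10E,13S)-15-iodo-2,6,10-trimethyl-13-(prop-1-en-2-yl)pentadeca-2,6,10-trien-1-yl]oxy}dimethylsilane | C=C(C)[C@@H](C/C=C(\C)CC/C=C(/C)CC/C=C(/C)CO[Si](C)(C)C(C)(C)C)CCI | intermediate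
19 | methyl (5R)-2-[bis(2,2,2-trifluoroethoxy)phosphoryl]-5-[(2E,6Z,10Z)-12-{[tert-butyl(dimethyl)silyl]oxy}-3,7,11-trimethyldodeca-2,6,10-trien-1-yl]-6-methylhept-6-enoate | C=C(C)[C@@H](C/C=C(\C)CC/C=C(/C)CC/C=C(/C)CO[Si](C)(C)C(C)(C)C)CCC(C(=O)OC)P(=O)(OCC(F)(F)F)OCC(F)(F)F | intermediate
20 | 3-bromofuran | Brc1ccoc1 | starting material
21 | prop-2-en-1-ol (allyl alcohol) | C=CCO | starting material
22 | 3-(furan-3-yl)propanal | O=CCCc1ccoc1 | intermediate
23 | methyl (2Z,5R)-5-[(2E,6Z,10Z)-12-{[tert-butyl(dimethyl)silyl]oxy}-3,7,11-trimethyldodeca-2,6,10-trien-1-yl]-2-[3-(furan-3-yl)propylidene]-6-methylhept-6-enoate | C=C(C)[C@@H](C/C=C(\C)CC/C=C(/C)CC/C=C(/C)CO[Si](C)(C)C(C)(C)C)CC/C(=C/CCc1ccoc1)C(=O)OC | intermediate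
24 | methyl (2Z,5R)-2-[3-(furan-3-yl)propylidene]-5-[(2E,6Z,10Z)-12-hydroxy-3,7,11-trimethyldodeca-2,6,10-trien-1-yl]-6-methylhept-6-enoate (hydroxy ester) | C=C(C)[C@@H](C/C=C(\C)CC/C=C(/C)CC/C=C(/C)CO)CC/C(=C/CCc1ccoc1)C(=O)OC | intermediate
25 | (2Z,5R)-2-[3-(furan-3-yl)propylidene]-5-[(2E,6Z,10Z)-12-hydroxy-3,7,11-trimethyldodeca-2,6,10-trien-1-yl]-6-methylhept-6-enoic acid | C=C(C)[C@@H](C/C=C(\C)CC/C=C(/C)CC/C=C(/C)CO)CC/C(=C/CCc1ccoc1)C(=O)O | target

**Step count and risks**

Total step count: 14. Longest linear sequence: 13 steps (steps 1 to 11, then 13 and 14); step 12 makes the side fragment 22.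

The three steps most likely to fail:

Risk 1, step 8 (the proposed new dienamine allylation). It can fail through attack of 12 at the γ-carbon of 14 (giving a linear, achiral enal), through N-allylation of the catalyst, or through a low ee. The fallback uses known auxiliary chemistry, sets out from 12 and comes back at 15. (R)-4-Benzyloxazolidin-2-one is acylated with 3-methylbut-2-enoyl chloride (n-BuLi, THF, −78 °C) to give (R)-4-benzyl-3-(3-methylbut-2-enoyl)oxazolidin-2-one F1. Its sodium dienolate (NaN(SiMe3)2, THF, −78 °C) is alkylated by 12 at the α-carbon, on the face away from the benzyl group and with the same deconjugation to the isopropenyl group, to give (R)-4-benzyl-3-[(2R,4E,8Z,12Z)-14-{[tert-butyl(dimethyl)silyl]oxy}-5,9,13-trimethyl-2-(prop-1-en-2-yl)tetradeca-4,8,12-trienoyl]oxazolidin-2-one F2. LiBH4 (MeOH, Et2O, 0 °C) removes the auxiliary and gives (2R,4E,8Z,12Z)-14-{[tert-butyl(dimethyl)silyl]oxy}-5,9,13-trimethyl-2-(prop-1-en-2-yl)tetradeca-4,8,12-trien-1-ol F3. Dess–Martin periodinane (NaHCO3, CH2Cl2, 0 °C) oxidises F3 to 15.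

Risk 2, step 1 (mono-ozonolysis of a diene with two equal alkenes). Over-ozonolysis and peroxidic by-products can cut the yield of 3 badly. The fallback sets out from 1 and comes back at 3. One equivalent of mCPBA (CH2Cl2, 0 °C) gives the stable mono-epoxide (Z)-1,5-dimethyl-9-oxabicyclo[6.1.0]non-4-ene F4, which is separated from unchanged 1 (recycled) and from the bis-epoxide. H5IO6 (THF/H2O, 0 °C) cleaves the epoxide to keto aldehyde 2, which is acetalised as in step 1 (MeOH, TsOH) to give 3.

Risk 3, step 10 (hydrozirconation of the vinyl group next to an isopropenyl group on the same carbon). Partial reaction at the isopropenyl group or incomplete iodinolysis would give mixtures. The fallback sets out from 16 and comes back at 18. Disiamylborane (THF, 0 °C), which discriminates strongly between mono- and 1,1-disubstituted alkenes, followed by NaOH/H2O2, gives (3S,5E,9Z,13Z)-15-{[tert-butyl(dimethyl)silyl]oxy}-6,10,14-trimethyl-3-(prop-1-en-2-yl)pentadeca-5,9,13-trien-1-ol F5. I2, PPh3 and imidazole (CH2Cl2, 0 °C) convert F5 into 18.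

**Further compounds**

F1 | step 8 | (R)-4-benzyl-3-(3-methylbut-2-enoyl)oxazolidin-2-one | CC(C)=CC(=O)N1C(=O)OC[C@H]1Cc1ccccc1
F2 | step 8 | (R)-4-benzyl-3-[(2R,4E,8Z,12Z)-14-{[tert-butyl(dimethyl)silyl]oxy}-5,9,13-trimethyl-2-(prop-1-en-2-yl)tetradeca-4,8,12-trienoyl]oxazolidin-2-one | C=C(C)[C@@H](C/C=C(\C)CC/C=C(/C)CC/C=C(/C)CO[Si](C)(C)C(C)(C)C)C(=O)N1C(=O)OC[C@H]1Cc1ccccc1
F3 | step 8 | (2R,4E,8Z,12Z)-14-{[tert-butyl(dimethyl)silyl]oxy}-5,9,13-trimethyl-2-(prop-1-en-2-yl)tetradeca-4,8,12-trien-1-ol | C=C(C)[C@@H](C/C=C(\C)CC/C=C(/C)CC/C=C(/C)CO[Si](C)(C)C(C)(C)C)CO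
F4 | step 1 | (Z)-1,5-dimethyl-9-oxabicyclo[6.1.0]non-4-ene (racemic cis-epoxide) | C/C1=C/CCC2(C)OC2CC1
F5 | step 10 | (3S,5E,9Z,13Z)-15-{[tert-butyl(dimethyl)silyl]oxy}-6,10,14-trimethyl-3-(prop-1-en-2-yl)pentadeca-5,9,13-trien-1-ol | C=C(C)[C@@H](C/C=C(\C)CC/C=C(/C)CC/C=C(/C)CO[Si](C)(C)C(C)(C)C)CCO
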